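**Plan**

1. Numbering: the ring is numbered as cyclohex-4-ene-1,3-diol (C1 tertiary carbinol, C3 secondary carbinol) and the side chain C1′ (on C1) to C16′ (on phenyl). The retrosynthesis cuts, in this order, C13′–C14′ (alkenyl CH to the first CH2 of the 3-phenylpropyl end), the two O–Si bonds, ring C4=C5, ring C1–C6, C1–C1′ and C11′–C12′.
2. Forward: acetylide alkylation (C11′–C12′) gives the C13 chain, which is joined to the C1–C4 unit as a ketone (C1–C1′). A tethered acetate then closes a temporary lactone ring at C1–C6, the lactone is opened to an allyl arm, and metathesis closes the cyclohexene, the only ring of the target, at C4=C5. The alkyne C12′≡C13′ is then unmasked, borylated and coupled at C13′–C14′.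
3. Enabling feature: C12′=C13′ is an isolated cis CH=CH, remote from the ring, whose C13′ carries only H, C12′ and the sp3 carbon C14′. With boron on C13′, both C13′ and C14′ become boron-bound nucleophilic ligands of like polarity that iodine couples oxidatively, and the same event turns the E alkenylboron geometry into the Z alkene.
4. Stereochemistry: C3 comes from ethyl (3S)-3-hydroxypent-4-enoate. C1 is set from C3 by 1,3-induction in the chelated chair transition state of a samarium enolate cyclisation. The Z geometry follows from syn hydroboration (E) and the anti-addition/anti-elimination course of the coupling.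

Key step: step 12

Assumption: ethyl (3S)-3-hydroxypent-4-enoate is taken as a purchasable enantiopure building block (it is otherwise accessible by lipase resolution of the racemate); its C3 becomes C3 of the target unchanged.

**Route**

Step 1
Reactants: 1 1,11-dibromoundecane; 2 lithium (trimethylsilyl)acetylide
Product: 3 (13-bromotridec-1-yn-1-yl)trimethylsilane
Conditions: 2 (1 equiv) added to 1 (3 equiv), THF/DMPU, −78 °C to rt; excess 1 recovered by bulb-to-bulb distillation
Reagents that add atoms: none
Why: SN2 alkylation of the lithium acetylide by a primary bromide (acetylide alkylation) in a dipolar cosolvent should give 3, and the threefold excess of the symmetric dibromide should keep double substitution low.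

Step 2
Reactants: 4 ethyl (3S)-3-hydroxypent-4-enoate
Product: 5 (3S)-3-hydroxy-N-methoxy-N-methylpent-4-enamide
Conditions: MeNH(OMe)·HCl (2.5 equiv), i-PrMgCl (5.5 equiv), THF, −20 to 0 °C
Reagents that add atoms: N,O-dimethylhydroxylamine hydrochloride, CNOC.Cl
Why: The chloromagnesium amide formed in the flask should displace ethoxide from the ester (ester to N-methoxy-N-methylamide aminolysis) at low temperature without touching C3, the deprotonated hydroxyl being a poor leaving group for β-elimination.

Step 3
Reactants: 3 (13-bromotridec-1-yn-1-yl)trimethylsilane; 5 (3S)-3-hydroxy-N-methoxy-N-methylpent-4-enamide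
Product: 7 (3S)-3-hydroxy-18-(trimethylsilyl)octadec-1-en-17-yn-5-one, via Grignard reagent 6 (not isolated)
Conditions: (a) 3, Mg, THF, 40 °C; (b) 5, i-PrMgCl (1 equiv), THF, −20 °C, then 6 (1.6 equiv), 0 °C to rt; cold aq. NH4Cl
Reagents that add atoms: none
Why: Weinreb ketone synthesis, in which Grignard reagent 6 should add once to the N-methoxy-N-methylamide because the magnesium-chelated tetrahedral adduct only collapses on work-up, the hydroxyl being deprotonated beforehand so that it does not quench 6, and C3 is not touched.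

Step 4
Reactants: 7 (3S)-3-hydroxy-18-(trimethylsilyl)octadec-1-en-17-yn-5-one; 8 bromoacetyl bromide
Product: 9 (3S)-5-oxo-18-(trimethylsilyl)octadec-1-en-17-yn-3-yl bromoacetate
Conditions: pyridine (1.5 equiv), CH2Cl2, −40 to 0 °C
Reagents that add atoms: none
Why: O-acylation of the secondary allylic alcohol by the acid bromide (esterification) should be fast at low temperature with pyridine as a weak base, conditions chosen so that E1cB loss of the new β-acyloxy group from the ketone stays slow.

Step 5
Reactants: 9 (3S)-5-oxo-18-(trimethylsilyl)octadec-1-en-17-yn-3-yl bromoacetate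
Product: 11 (4R,6S)-6-ethenyl-4-hydroxy-4-[13-(trimethylsilyl)tridec-12-yn-1-yl]oxan-2-one, via samarium enolate 10 (not isolated)
Conditions: SmI2 (2.2 equiv), THF, −78 °C; aq. NH4Cl
Reagents that add atoms: none
Why: Intramolecular Reformatsky reaction promoted by SmI2, in which two-electron reduction of the C–Br bond gives samarium enolate 10 whose trivalent samarium also binds the ketone oxygen, so the aldol ring closure should run through a chair with the vinyl group at lactone C6 and the long chain at lactone C4 equatorial and the ketone oxygen axial, which sets C4 as R (hydroxyl trans to vinyl) by 1,3-induction from C6.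

Step 6
Reactants: 11 (4R,6S)-6-ethenyl-4-hydroxy-4-[13-(trimethylsilyl)tridec-12-yn-1-yl]oxan-2-one
Product: 12 (4R,6S)-6-ethenyl-4-[13-(trimethylsilyl)tridec-12-yn-1-yl]oxane-2,4-diol (mixture of anomers at C2)
Conditions: i-Bu2AlH (2.2 equiv), CH2Cl2, −78 °C; aq. KNaC4H4O6 (potassium sodium tartrate)
Reagents that add atoms: none
Why: Partial reduction of the lactone by i-Bu2AlH at −78 °C should stop at the lactol because the aluminium hemiacetal is stable in the cold, one further equivalent being consumed by the tertiary hydroxyl, and no stereocenter of the carbon chain is affected.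

Step 7
Reactants: 12 (4R,6S)-6-ethenyl-4-[13-(trimethylsilyl)tridec-12-yn-1-yl]oxane-2,4-diol
Product: 13 (3S,5S)-5-[13-(trimethylsilyl)tridec-12-yn-1-yl]octa-1,7-diene-3,5-diol
Conditions: Ph3PCH3Br (5 equiv), n-BuLi (4.8 equiv), THF, 0 °C, then 12, 0 °C to rt
Reagents that add atoms: methyltriphenylphosphonium bromide, C[P+](c1ccccc1)(c1ccccc1)c1ccccc1.[Br-]
Why: Wittig methylenation of the open hydroxy-aldehyde form of 12 should turn the former bromoacetate carbonyl carbon into the internal alkene carbon of an allyl group and free the C3 hydroxyl, lithium counter-ions being chosen to slow retro-aldol cleavage of the β-alkoxy aldehyde.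

Step 8
Reactants: 13 (3S,5S)-5-[13-(trimethylsilyl)tridec-12-yn-1-yl]octa-1,7-diene-3,5-diol
Product: 14 (1S,3S)-1-[13-(trimethylsilyl)tridec-12-yn-1-yl]cyclohex-4-ene-1,3-diol
Conditions: second-generation Grubbs catalyst RuCl2(=CHPh)(PCy3)(H2IMes) (3 mol %), CH2Cl2 (5 mM), 40 °C
Reagents that add atoms: none
Why: Ring-closing metathesis of the 1,7-diene should close the cyclohexene at C4=C5 with loss of ethylene, six-membered ring formation being fast and the silyl-capped alkyne being a poor partner for the ruthenium carbene, and neither stereocenter is touched so the 1,3-diol comes out cis.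

Step 9
Reactants: 14 (1S,3S)-1-[13-(trimethylsilyl)tridec-12-yn-1-yl]cyclohex-4-ene-1,3-diol
Product: 15 (1S,3S)-1-[13-(trimethylsilyl)tridec-12-yn-1-yl]cyclohex-4-ene-1,3-diol bis(triethylsilyl) ether
Conditions: Et3SiOTf (3 equiv), 2,6-lutidine (4 equiv), CH2Cl2, −78 to 0 °C
Reagents that add atoms: triethylsilyl trifluoromethanesulfonate, CC[Si](CC)(CC)OS(=O)(=O)C(F)(F)F
Why: Silylation with the silyl triflate and 2,6-lutidine should cap both the secondary and the hindered tertiary hydroxyl (silyl ether protection), which is needed because the next steps use a hydridoborane and an alkyllithium.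

Step 10
Reactants: 15 (1S,3S)-1-[13-(trimethylsilyl)tridec-12-yn-1-yl]cyclohex-4-ene-1,3-diol bis(triethylsilyl) ether
Product: 16 (1S,3S)-1-(tridec-12-yn-1-yl)cyclohex-4-ene-1,3-diol bis(triethylsilyl) ether
Conditions: K2CO3 (0.5 equiv), MeOH/THF, rt
Reagents that add atoms: none
Why: Base-catalysed methanolysis should cleave the C(sp)–Si bond only (protodesilylation of an alkynylsilane), since triethylsilyl ethers of alcohols are stable to K2CO3 in MeOH at room temperature.

Step 11
Reactants: 16 (1S,3S)-1-(tridec-12-yn-1-yl)cyclohex-4-ene-1,3-diol bis(triethylsilyl) ether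
Product: 17 2-{(1E)-13-[(1S,3S)-1,3-bis(triethylsilyloxy)cyclohex-4-en-1-yl]tridec-1-en-1-yl}-4,4,5,5-tetramethyl-1,3,2-dioxaborolane
Conditions: pinacolborane (1.5 equiv), Cp2Zr(H)Cl (10 mol %), Et3N (10 mol %), neat, 60 °C
Reagents that add atoms: pinacolborane, [H]B1OC(C)(C)C(C)(C)O1
Why: Hydroboration of the terminal alkyne with pinacolborane catalysed by Cp2Zr(H)Cl should give only the E-1-alkenylboronate by syn, anti-Markovnikov addition, the disubstituted ring alkene being far less reactive toward hydrozirconation.

Step 12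
Reactants: 17 2-{(1E)-13-[(1S,3S)-1,3-bis(triethylsilyloxy)cyclohex-4-en-1-yl]tridec-1-en-1-yl}-4,4,5,5-tetramethyl-1,3,2-dioxaborolane; 18 1-iodo-3-phenylpropane
Product: 22 (1S,3S)-1-[(12Z)-16-phenylhexadec-12-en-1-yl]cyclohex-4-ene-1,3-diol bis(triethylsilyl) ether, via 3-phenylpropyllithium 19 (not isolated), via lithium boronate complex 20 (not isolated), via iodoalkylboronate 21 (not isolated)
Conditions: (a) 18 (1.3 equiv), t-BuLi (2.6 equiv), Et2O, −78 °C; (b) 17, THF, −78 °C; (c) I2 (1.3 equiv), THF, −78 °C; (d) NaOMe (3 equiv), MeOH, −78 °C to rt; aq. Na2S2O3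
Reagents that add atoms: none
Why: Iodine–lithium exchange turns 18 into 3-phenylpropyllithium 19, which adds to the vacant boron orbital of 17 to give boronate complex 20, so that the two carbons to be joined (alkenyl C13′ and alkyl C14′) both sit on boron as nucleophilic ligands. Iodine then attacks the electron-rich alkene of 20 at C12′ and the 3-phenylpropyl group shifts from boron to C13′ anti to the iodonium bridge (1,2-metallate rearrangement) to give iodoalkylboronate 21, from which methoxide expels boron and iodide by anti elimination. The closest known reaction type is the Zweifel olefination, the transition-metal-free oxidative coupling of an alkenylboronic ester with an organolithium. No ring is closed and no tetrahedral stereocenter remains in the product; the one new stereo-element, the Z geometry of C12′=C13′, is fixed by the E geometry of 17 together with the anti-addition and anti-elimination course of the mechanism. The step needs chemoselectivity for the side-chain alkene over the ring C4=C5 alkene and for carbon over oxygen migration: the negative charge on boron makes the alkene of 20 far more reactive toward iodine at −78 °C than the neutral ring alkene, the primary alkyl ligand migrates in preference to the pinacol oxygens, and the silyl ethers keep both hydroxyls away from the alkyllithium and from iodine.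

Step 13
Reactants: 22 (1S,3S)-1-[(12Z)-16-phenylhexadec-12-en-1-yl]cyclohex-4-ene-1,3-diol bis(triethylsilyl) ether
Product: 23 (1S,3S)-1-[(12Z)-16-phenylhexadec-12-en-1-yl]cyclohex-4-ene-1,3-diol
Conditions: HF·pyridine, pyridine/THF, 0 °C to rt
Reagents that add atoms: none
Why: Fluoride-driven cleavage of both Si–O bonds (silyl ether deprotection), buffered by pyridine, should free the diol without ionising the allylic alcohol or isomerising the Z alkene.

**Compound list**

1 | 1,11-dibromoundecane | BrCCCCCCCCCCCBr | starting material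
2 | lithium (trimethylsilyl)acetylide | [Li]C#C[Si](C)(C)C | starting material
3 | (13-bromotridec-1-yn-1-yl)trimethylsilane | BrCCCCCCCCCCCC#C[Si](C)(C)C | intermediate
4 | ethyl (3S)-3-hydroxypent-4-enoate | C=C[C@@H](O)CC(=O)OCC | starting material
5 | (3S)-3-hydroxy-N-methoxy-N-methylpent-4-enamide | C=C[C@@H](O)CC(=O)N(C)OC | intermediate
6 | [13-(trimethylsilyl)tridec-12-yn-1-yl]magnesium bromide (not isolated) | Br[Mg]CCCCCCCCCCCC#C[Si](C)(C)C | intermediate
7 | (3S)-3-hydroxy-18-(trimethylsilyl)octadec-1-en-17-yn-5-one | C=C[C@@H](O)CC(=O)CCCCCCCCCCCC#C[Si](C)(C)C | intermediate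
8 | bromoacetyl bromide | BrCC(Br)=O | starting material
9 | (3S)-5-oxo-18-(trimethylsilyl)octadec-1-en-17-yn-3-yl bromoacetate | C=C[C@@H](OC(=O)CBr)CC(=O)CCCCCCCCCCCC#C[Si](C)(C)C | intermediate
10 | diiodosamarium enolate of the acetate of 7 (not isolated) | C=C[C@@H](OC(=C)O[Sm](I)I)CC(=O)CCCCCCCCCCCC#C[Si](C)(C)C | intermediate
11 | (4R,6S)-6-ethenyl-4-hydroxy-4-[13-(trimethylsilyl)tridec-12-yn-1-yl]oxan-2-one | C=C[C@@H]1C[C@](O)(CCCCCCCCCCCC#C[Si](C)(C)C)CC(=O)O1 | intermediate
12 | (4R,6S)-6-ethenyl-4-[13-(trimethylsilyl)tridec-12-yn-1-yl]oxane-2,4-diol (mixture of anomers at C2) | C=C[C@@H]1C[C@](O)(CCCCCCCCCCCC#C[Si](C)(C)C)CC(O)O1 | intermediate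
13 | (3S,5S)-5-[13-(trimethylsilyl)tridec-12-yn-1-yl]octa-1,7-diene-3,5-diol | C=C[C@@H](O)C[C@](O)(CCCCCCCCCCCC#C[Si](C)(C)C)CC=C | intermediate
14 | (1S,3S)-1-[13-(trimethylsilyl)tridec-12-yn-1-yl]cyclohex-4-ene-1,3-diol | O[C@@H]1C=CC[C@@](O)(CCCCCCCCCCCC#C[Si](C)(C)C)C1 | intermediate
15 | (1S,3S)-1-[13-(trimethylsilyl)tridec-12-yn-1-yl]cyclohex-4-ene-1,3-diol bis(triethylsilyl) ether | CC[Si](CC)(CC)O[C@@H]1C=CC[C@@](O[Si](CC)(CC)CC)(CCCCCCCCCCCC#C[Si](C)(C)C)C1 | intermediate
16 | (1S,3S)-1-(tridec-12-yn-1-yl)cyclohex-4-ene-1,3-diol bis(triethylsilyl) ether | CC[Si](CC)(CC)O[C@@H]1C=CC[C@@](O[Si](CC)(CC)CC)(CCCCCCCCCCCC#C)C1 | intermediate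
17 | 2-{(1E)-13-[(1S,3S)-1,3-bis(triethylsilyloxy)cyclohex-4-en-1-yl]tridec-1-en-1-yl}-4,4,5,5-tetramethyl-1,3,2-dioxaborolane | CC[Si](CC)(CC)O[C@@H]1C=CC[C@@](O[Si](CC)(CC)CC)(CCCCCCCCCCC/C=C/B2OC(C)(C)C(C)(C)O2)C1 | intermediate
18 | 1-iodo-3-phenylpropane | ICCCc1ccccc1 | starting material
19 | 3-phenylpropyllithium (not isolated) | [Li]CCCc1ccccc1 | intermediate
20 | lithium {(1E)-13-[(1S,3S)-1,3-bis(triethylsilyloxy)cyclohex-4-en-1-yl]tridec-1-en-1-yl}(3-phenylpropyl)(pinacolato)borate (not isolated) | [Li+].CC[Si](CC)(CC)O[C@@H]1C=CC[C@@](O[Si](CC)(CC)CC)(CCCCCCCCCCC/C=C/[B-]2(CCCc3ccccc3)OC(C)(C)C(C)(C)O2)C1 | intermediate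
21 | 2-{5-iodo-1-phenyl-16-[(1S,3S)-1,3-bis(triethylsilyloxy)cyclohex-4-en-1-yl]hexadecan-4-yl}-4,4,5,5-tetramethyl-1,3,2-dioxaborolane (not isolated; anti adduct, the (4S,5S) form is drawn, the (4R,5R) form is expected beside it and gives the same alkene) | CC[Si](CC)(CC)O[C@@H]1C=CC[C@@](O[Si](CC)(CC)CC)(CCCCCCCCCCC[C@H](I)[C@@H](B2OC(C)(C)C(C)(C)O2)CCCc2ccccc2)C1 | intermediate
22 | (1S,3S)-1-[(12Z)-16-phenylhexadec-12-en-1-yl]cyclohex-4-ene-1,3-diol bis(triethylsilyl) ether | CC[Si](CC)(CC)O[C@@H]1C=CC[C@@](O[Si](CC)(CC)CC)(CCCCCCCCCCC/C=C\CCCc2ccccc2)C1 | intermediate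
23 | (1S,3S)-1-[(12Z)-16-phenylhexadec-12-en-1-yl]cyclohex-4-ene-1,3-diol | O[C@@H]1C=CC[C@@](O)(CCCCCCCCCCC/C=C\CCCc2ccccc2)C1 | target

**Step count**

Total: 13 steps. Longest linear sequence: 12 steps (step 1 or step 2, then steps 3 to 13).

**Steps most likely to fail**

Step 5. What may go wrong: β-elimination of the bromoacetoxy group from the ketone before the enolate closes, simple reductive loss of bromine without ring closure, or poor facial selectivity at the ketone. The fallback sets out from 5 and comes back at 13. Amide 5 is deprotonated with i-PrMgCl and treated with allylmagnesium bromide in THF at −78 °C to give (6S)-6-hydroxyocta-1,7-dien-4-one F1. F1 is then treated in CH2Cl2/Et2O at −78 °C with MgBr2·OEt2 and an excess of Grignard reagent 6. A six-membered magnesium chelate between the alkoxide and the ketone oxygen, with vinyl and allyl equatorial, should steer the chain to the axial position (chelation-controlled 1,3-induction) and give 13 directly. The chain is thus attached last, at the tertiary carbon. The β,γ-unsaturated ketone has to be kept cold and neutral to avoid enolisation and double-bond migration.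

Step 7. What may go wrong: retro-aldol cleavage or dehydration of the β-hydroxy aldehyde under the basic ylide conditions, or sluggish opening of the lactol. The fallback sets out from 11 and comes back at 13. Lactone 11 is opened with MeNH(OMe)·HCl and AlMe3 in CH2Cl2 to (3R,5S)-3,5-dihydroxy-N-methoxy-N-methyl-3-[13-(trimethylsilyl)tridec-12-yn-1-yl]hept-6-enamide F2. The syn-1,3-diol is locked with 2,2-dimethoxypropane and pyridinium p-toluenesulfonate as 2-{(4R,6S)-6-ethenyl-2,2-dimethyl-4-[13-(trimethylsilyl)tridec-12-yn-1-yl]-1,3-dioxan-4-yl}-N-methoxy-N-methylacetamide F3. Reduction with i-Bu2AlH at −78 °C gives 2-{(4R,6S)-6-ethenyl-2,2-dimethyl-4-[13-(trimethylsilyl)tridec-12-yn-1-yl]-1,3-dioxan-4-yl}acetaldehyde F4, which has no free β-alkoxide. Wittig methylenation gives (4S,6S)-6-ethenyl-2,2-dimethyl-4-(prop-2-en-1-yl)-4-[13-(trimethylsilyl)tridec-12-yn-1-yl]-1,3-dioxane F5. Aqueous acetic acid in THF removes the acetonide and returns 13.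

Step 12. What may go wrong: incomplete formation of the boronate complex, competing iodination of the ring alkene, or erosion of the alkene geometry through a non-stereospecific elimination. The fallback sets out from 16 and comes back at 22, and makes the same C13′–C14′ bond at the alkyne oxidation level. Alkyne 16 is deprotonated with n-BuLi in THF/DMPU and alkylated with 18 to give (1S,3S)-1-(16-phenylhexadec-12-yn-1-yl)cyclohex-4-ene-1,3-diol bis(triethylsilyl) ether F6. Syn semihydrogenation with H2 over Pd on CaCO3 poisoned with Pb(OAc)2, in the presence of quinoline, should then give 22 and leave the ring alkene alone.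

**Further compounds**

F1 | step 5 | (6S)-6-hydroxyocta-1,7-dien-4-one | C=C[C@@H](O)CC(=O)CC=C
F2 | step 7 | (3R,5S)-3,5-dihydroxy-N-methoxy-N-methyl-3-[13-(trimethylsilyl)tridec-12-yn-1-yl]hept-6-enamide | C=C[C@@H](O)C[C@](O)(CCCCCCCCCCCC#C[Si](C)(C)C)CC(=O)N(C)OC
F3 | step 7 | 2-{(4R,6S)-6-ethenyl-2,2-dimethyl-4-[13-(trimethylsilyl)tridec-12-yn-1-yl]-1,3-dioxan-4-yl}-N-methoxy-N-methylacetamide | C=C[C@@H]1C[C@](CCCCCCCCCCCC#C[Si](C)(C)C)(CC(=O)N(C)OC)OC(C)(C)O1
F4 | step 7 | 2-{(4R,6S)-6-ethenyl-2,2-dimethyl-4-[13-(trimethylsilyl)tridec-12-yn-1-yl]-1,3-dioxan-4-yl}acetaldehyde | C=C[C@@H]1C[C@](CCCCCCCCCCCC#C[Si](C)(C)C)(CC=O)OC(C)(C)O1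
F5 | step 7 | (4S,6S)-6-ethenyl-2,2-dimethyl-4-(prop-2-en-1-yl)-4-[13-(trimethylsilyl)tridec-12-yn-1-yl]-1,3-dioxane | C=C[C@@H]1C[C@](CCCCCCCCCCCC#C[Si](C)(C)C)(CC=C)OC(C)(C)O1
F6 | step 12 | (1S,3S)-1-(16-phenylhexadec-12-yn-1-yl)cyclohex-4-ene-1,3-diol bis(triethylsilyl) ether | CC[Si](CC)(CC)O[C@@H]1C=CC[C@@](O[Si](CC)(CC)CC)(CCCCCCCCCCCC#CCCCc2ccccc2)C1
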